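**Assumption:** the target has no stereocentre and no stereogenic double bond (the prenyl alkene carries two identical methyls), so it is achiral and the structure as written is the single species to be made.

## Retrosynthetic overview

1. Target 10 ⇐ one-pot unmasking of protected isoflavone 9: BCl3 removes the two MOM groups and, by chelation to C4=O, only the 5-OMe.
2. 9 ⇐ key step: dehydrogenative radical C–H/C–H coupling of enaminone 7 (radical cation at Cα) with 1,3-bis(methoxymethoxy)benzene 8. This forms C3–C1′, and the pyranone ring then closes (O1–C2) with loss of Me2NH.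
3. 7 ⇐ DMF-DMA condensation ⇐ acetophenone 6 ⇐ ortho-acetylation of the symmetric phenol 5. The symmetry of 5 fixes the 5-O / 6-prenyl / 7-O pattern.
4. 5 ⇐ Ir C–H borylation/oxidation of 4 ⇐ ortho-lithiation/prenylation of 1,3-dimethoxybenzene 2 ⇐ resorcinol 1. Arene 8 also comes from resorcinol.
5. Ring order: both benzene rings come preformed from resorcinol; the pyranone ring is the only ring built, and it is built last, in the key step.

## Route

**Step 1**
Reactants: 1, resorcinol
Product: 2, 1,3-dimethoxybenzene
Conditions: MeI, K2CO3, acetone, reflux
Reagents that add atoms: iodomethane, CI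
Why: Williamson O-methylation of both phenols; one methyl becomes the 7-OMe of the target and the other masks the future 5-OH.

**Step 2**
Reactants: 2, 1,3-dimethoxybenzene; 3, prenyl bromide (1-bromo-3-methylbut-2-ene)
Product: 4, 1,3-dimethoxy-2-(3-methylbut-2-en-1-yl)benzene
Conditions: n-BuLi, THF, 0 °C → rt; then CuI (5 mol %), 3, −78 °C → rt
Reagents that add atoms: none (the prenyl unit comes from reactant 3)
Why: Directed ortho-metalation at the doubly activated C2 between the two OMe groups, then SN2 allylation (Cu suppresses SN2′), puts the prenyl group between the two oxygens.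

**Step 3**
Reactants: 4
Product: 5, 3,5-dimethoxy-4-(3-methylbut-2-en-1-yl)phenol
Conditions: [Ir(OMe)(cod)]2 (1.5 mol %), dtbpy (3 mol %), B2pin2, THF, 80 °C; then aq. NaOH, 30 % H2O2, 0 °C → rt (one pot)
Reagents that add atoms: hydrogen peroxide, OO (B2pin2 is only transient)
Why: Sterically controlled Ir-catalysed C–H borylation goes to the only ring C–H with no ortho substituent (C5, para to the prenyl group); alkaline peroxide oxidises the boronate to the phenol and leaves the trisubstituted alkene alone.

**Step 4**
Reactants: 5
Product: 6, 1-[6-hydroxy-2,4-dimethoxy-3-(3-methylbut-2-en-1-yl)phenyl]ethan-1-one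
Conditions: POCl3, N,N-dimethylacetamide (1.2 equiv), MeCN, 0 → 50 °C; then aq. NaOAc, 60 °C
Reagents that add atoms: N,N-dimethylacetamide, CC(=O)N(C)C (acetyl carbons); water, O (ketone oxygen on iminium hydrolysis)
Why: Vilsmeier–Haack acetylation of a phloroglucinol-type ring; the para position is blocked and the two ortho positions are symmetry-equivalent, so one regioisomer forms, and no strong Brønsted or Lewis acid is present to attack the prenyl group.

**Step 5**
Reactants: 6
Product: 7, (E)-3-(dimethylamino)-1-[6-hydroxy-2,4-dimethoxy-3-(3-methylbut-2-en-1-yl)phenyl]prop-2-en-1-one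
Conditions: DMF-DMA (2 equiv), toluene, 95 °C
Reagents that add atoms: N,N-dimethylformamide dimethyl acetal, COC(OC)N(C)C
Why: Standard condensation of a methyl ketone with DMF-DMA gives the (E)-enaminone; the hydrogen-bonded ortho-OH is not methylated.

**Step 6**
Reactants: 1, resorcinol
Product: 8, 1,3-bis(methoxymethoxy)benzene
Conditions: MOMCl, i-Pr2NEt, CH2Cl2, 0 °C → rt
Reagents that add atoms: chloromethyl methyl ether, COCCl
Why: Acetal protection keeps the arene electron-rich for the coupling and blocks the B-ring ortho oxygen, which would otherwise trap the iminium carbon 5-exo and give a 3-aroylbenzofuran.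

**Step 7 (key step)**
Reactants: 7; 8 (4 equiv, excess recoverable)
Product: 9, 3-[2,4-bis(methoxymethoxy)phenyl]-5,7-dimethoxy-6-(3-methylbut-2-en-1-yl)-4H-chromen-4-one
Conditions: graphite(+) | Pt(−), undivided cell, constant current 5 mA, 2.4 F mol⁻¹, n-Bu4NBF4 (0.1 M), MeCN/HFIP 4:1, rt; then 50 °C, 1 h
Reagents that add atoms: none
Why: Proposed new method: anodic one-electron oxidation of the enaminone (estimated to be the most easily oxidised π-system present, ahead of arene 8 and the prenyl alkene) gives a radical cation whose electrophilic α-carbon radical adds to C4 of 8 (para to one OMOM, ortho to the other, the most nucleophilic and least hindered site); a second oxidation and proton loss re-aromatise the ring, and the ortho-phenol then closes 6-exo onto the iminium carbon and expels Me2NH to give the chromone, with H2 evolved at the cathode. The closest known reaction types are the oxidative radical C3-functionalisation/annulation of o-hydroxyaryl enaminones to 3-substituted chromones and the homolytic aromatic substitution of electron-rich arenes by electrophilic α-carbonyl and enamine radical cations.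

**Step 8**
Reactants: 9
Product: 10, 7-O-methylluteone (target)
Conditions: BCl3 (5 equiv), CH2Cl2, −78 → −20 °C; then MeOH, aq. NaHCO3, cold
Reagents that add atoms: none
Why: BCl3 cleaves both aryl MOM acetals and, through chelation to the C4 carbonyl, only the peri 5-OMe; the 7-OMe has no chelating neighbour and survives, and the low temperature with the 5-oxygen held on boron until quench limits prenyl cyclisation.

## Compound list

1 | resorcinol (benzene-1,3-diol) | Oc1cccc(O)c1 | starting material
2 | 1,3-dimethoxybenzene | COc1cccc(OC)c1 | intermediate
3 | prenyl bromide (1-bromo-3-methylbut-2-ene) | CC(C)=CCBr | starting material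
4 | 1,3-dimethoxy-2-(3-methylbut-2-en-1-yl)benzene | COc1cccc(OC)c1CC=C(C)C | intermediate
5 | 3,5-dimethoxy-4-(3-methylbut-2-en-1-yl)phenol | COc1cc(O)cc(OC)c1CC=C(C)C | intermediate
6 | 1-[6-hydroxy-2,4-dimethoxy-3-(3-methylbut-2-en-1-yl)phenyl]ethan-1-one | CC(=O)c1c(O)cc(OC)c(CC=C(C)C)c1OC | intermediate
7 | (E)-3-(dimethylamino)-1-[6-hydroxy-2,4-dimethoxy-3-(3-methylbut-2-en-1-yl)phenyl]prop-2-en-1-one | CN(C)/C=C/C(=O)c1c(O)cc(OC)c(CC=C(C)C)c1OC | intermediate
8 | 1,3-bis(methoxymethoxy)benzene | COCOc1cccc(OCOC)c1 | intermediate
9 | 3-[2,4-bis(methoxymethoxy)phenyl]-5,7-dimethoxy-6-(3-methylbut-2-en-1-yl)-4H-chromen-4-one | COCOc1ccc(-c2coc3cc(OC)c(CC=C(C)C)c(OC)c3c2=O)c(OCOC)c1 | intermediate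
10 | 7-O-methylluteone, 3-(2,4-dihydroxyphenyl)-5-hydroxy-7-methoxy-6-(3-methylbut-2-en-1-yl)-4H-chromen-4-one | COc1cc2occ(-c3ccc(O)cc3O)c(=O)c2c(O)c1CC=C(C)C | target

## Summary

**Total steps:** 8

**Longest linear sequence:** 7 (steps 1, 2, 3, 4, 5, 7, 8); step 6 is a one-step branch.

**Three steps most likely to fail**

1. **Step 7.** Likely problems are enaminone homodimerisation, premature closure to the 3-unsubstituted chromone, and attack on the prenyl alkene or the free A-ring C–H. Fallback: iodinate 8 (NIS, MeCN) to 1-iodo-2,4-bis(methoxymethoxy)benzene and make the arene the radical. Reductive photoredox (10-phenylphenothiazine, 390 nm) generates the aryl radical, which adds to Cα of 7 and annulates to 9. This reverses the radical polarity with a pre-functionalised partner and costs one step.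

2. **Step 4.** The Vilsmeier acetylation may be sluggish at the di-ortho-flanked position, or the alkene may be damaged. Fallback: O-acetylate 5 (Ac2O, pyridine) and run a photo-Fries rearrangement (254 nm, MeCN). This is an acid-free radical-pair acyl shift, and the blocked para position allows only ketone 6. It costs one step.

3. **Step 8.** The 6-prenyl group may cyclise onto the new 5-OH, or HCl may add to the alkene. Fallback: change the protecting-group plan. Carry the B ring as the bis-TBS ether (TBSCl in step 6), cleave the 5-OMe with MgI2·OEt2 (neutral, chelation-controlled), then remove the silyl ethers with TBAF/AcOH. No strong acid is then present once the 5-OH is free; this costs one step.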